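**Plan**

- Retrosynthesis first removes the three phenolic benzyl ethers, then cuts the bond between ring A C2 and heptyl C1, then the depside ester bond between the ring B carbonyl and the ring A C4 oxygen.
- Forward: ring B is prepared as 2,4-di-O-benzylorsellinic acid and esterified onto the 4-hydroxyl of 2,4-dihydroxybenzaldehyde; the 2-hydroxyl is benzylated and the aldehyde oxidised to the acid.
- The heptyl chain is joined last but one, by carboxylate-directed palladation of the finished depside acid and coupling with potassium heptyltrifluoroborate; hydrogenolysis then frees the three phenols.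
- Enabling feature: in ring A the carboxyl carbon C1 sits between C6, which carries oxygen, and C2, so the acid has exactly one ortho C-H, and that carbon is where the chain belongs.
- Stereochemistry: the target has no stereocentre and no stereogenic double bond, so nothing has to be set.

Key step: step 7

Assumption: orsellinic acid, 2,4-dihydroxybenzaldehyde and 1-bromoheptane are taken as purchasable, and the acid is carried at the aldehyde oxidation level so that no carboxyl protecting group is needed.

**Step 1**
Reactants: 1 orsellinic acid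
Product: 2 benzyl 2,4-bis(benzyloxy)-6-methylbenzoate
Conditions: BnBr (3.3 equiv), K2CO3, DMF, rt then 50 °C
Reagents that add atoms: benzyl bromide, BrCc1ccccc1
Why: Williamson-type O-alkylation in which carbonate deprotonates the acid and both phenols and each oxygen displaces bromide by SN2, the carboxylate reacting first so that the decarboxylation-prone free acid is consumed before warming.

**Step 2**
Reactants: 2 benzyl 2,4-bis(benzyloxy)-6-methylbenzoate
Product: 3 2,4-bis(benzyloxy)-6-methylbenzoic acid
Conditions: KOH, DMSO/H2O, 80 °C; then aq. HCl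
Reagents that add atoms: potassium hydroxide, [K+].[OH-]
Why: Saponification of a di-ortho-substituted benzoate, for which poorly solvated hydroxide in wet DMSO is reactive enough, while the benzyl ethers are inert to base.

**Step 3**
Reactants: 3 2,4-bis(benzyloxy)-6-methylbenzoic acid; 4 2,4-dihydroxybenzaldehyde
Product: 6 4-formyl-3-hydroxyphenyl 2,4-bis(benzyloxy)-6-methylbenzoate, via mixed trifluoroacetic anhydride 5 (not isolated)
Conditions: (CF3CO)2O, toluene, 0 °C to rt
Reagents that add atoms: none
Why: Depside esterification through a mixed carboxylic-trifluoroacetic anhydride, which transfers the electron-rich aroyl group to the free 4-hydroxyl while the 2-hydroxyl is held in a hydrogen bond to the aldehyde and should stay unacylated.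

**Step 4**
Reactants: 6 4-formyl-3-hydroxyphenyl 2,4-bis(benzyloxy)-6-methylbenzoate
Product: 7 3-(benzyloxy)-4-formylphenyl 2,4-bis(benzyloxy)-6-methylbenzoate
Conditions: BnBr, K2CO3, DMF, rt to 40 °C
Reagents that add atoms: benzyl bromide, BrCc1ccccc1
Why: Williamson ether synthesis on the chelated phenol, tolerated by the aryl ester because its carbonyl is shielded by the ortho benzyloxy and ortho methyl groups of ring B.

**Step 5**
Reactants: 7 3-(benzyloxy)-4-formylphenyl 2,4-bis(benzyloxy)-6-methylbenzoate
Product: 8 2-(benzyloxy)-4-{[2,4-bis(benzyloxy)-6-methylbenzoyl]oxy}benzoic acid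
Conditions: NaClO2, NaH2PO4, 2-methyl-2-butene, t-BuOH/THF/H2O, 0 °C to rt
Reagents that add atoms: sodium chlorite, [Na+].[O-]Cl=O
Why: Pinnick oxidation, in which chlorous acid adds to the aldehyde and fragments to the acid while 2-methyl-2-butene traps the hypochlorous acid before it can chlorinate the electron-rich rings; ester and benzyl ethers are untouched.

**Step 6**
Reactants: 9 1-bromoheptane
Product: 12 potassium heptyltrifluoroborate, via heptylmagnesium bromide 10 (not isolated), via dimethyl heptylboronate 11 (not isolated)
Conditions: Mg, cat. I2, THF, reflux; B(OMe)3, THF, -78 °C to rt; aq. KHF2, 0 °C to rt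
Reagents that add atoms: trimethyl borate, COB(OC)OC; potassium hydrogen difluoride, F.[F-].[K+]
Why: Grignard formation, borylation of the Grignard reagent with a trialkyl borate and fluoride exchange with KHF2 form the standard route to primary alkyltrifluoroborates and should give a crystalline, air-stable salt.

**Step 7**
Reactants: 8 2-(benzyloxy)-4-{[2,4-bis(benzyloxy)-6-methylbenzoyl]oxy}benzoic acid; 12 potassium heptyltrifluoroborate
Product: 13 2-(benzyloxy)-4-{[2,4-bis(benzyloxy)-6-methylbenzoyl]oxy}-6-heptylbenzoic acid
Conditions: Pd(OAc)2 (10 mol%), N-acetyl-L-valine (20 mol%), Ag2CO3 (2 equiv), 1,4-benzoquinone (0.5 equiv), 12 (3 equiv), t-BuOH, 90 °C, sealed tube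
Reagents that add atoms: none
Why: The carboxylate of 8 binds divalent palladium and, assisted by the N-acetyl amino acid ligand, concerted metalation-deprotonation at the only free ortho C-H gives a five-membered aryl palladacycle; transmetalation of the heptyl group from boron and C(sp2)-C(sp3) reductive elimination then form the bond between ring A and heptyl C1, and Ag2CO3 returns zerovalent palladium to the divalent state. The reaction relied on is the carboxylate-directed, Pd(OAc)2-catalysed oxidative ortho C-H alkylation of benzoic acids with primary alkylboron reagents under Ag2CO3 and benzoquinone, applied here to a 2-alkoxy-4-acyloxybenzoic acid. No ring is closed and no stereocentre is formed. The step needs site selectivity, and the substrate secures it: the second ortho position of ring A carries the benzyloxy group, so only one C-H is within reach of the carboxylate and double alkylation is impossible, while ring B has no free acid and its ester carbonyl, twisted out of plane by two ortho substituents, is too weak a donor to direct palladation. The step also needs reductive elimination to outrun beta-hydride loss from the heptylpalladium species, which benzoquinone and the amino acid ligand are there to ensure, and the di-ortho-substituted aryl ester should withstand the carbonate base in the bulky, weakly nucleophilic alcohol.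

**Step 8**
Reactants: 13 2-(benzyloxy)-4-{[2,4-bis(benzyloxy)-6-methylbenzoyl]oxy}-6-heptylbenzoic acid
Product: 14 4-[(2,4-dihydroxy-6-methylbenzoyl)oxy]-2-heptyl-6-hydroxybenzoic acid
Conditions: H2 (1 atm), 10% Pd/C, EtOAc, rt
Reagents that add atoms: none
Why: Catalytic hydrogenolysis cleaves the three benzyl aryl ethers under neutral conditions at room temperature, leaving the aryl ester, the arenes, the alkyl chain and the decarboxylation-prone salicylic acid unit intact.

**Compound list**

1 | orsellinic acid (2,4-dihydroxy-6-methylbenzoic acid) | Cc1cc(O)cc(O)c1C(=O)O | starting material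
2 | benzyl 2,4-bis(benzyloxy)-6-methylbenzoate | Cc1cc(OCc2ccccc2)cc(OCc2ccccc2)c1C(=O)OCc1ccccc1 | intermediate
3 | 2,4-bis(benzyloxy)-6-methylbenzoic acid | Cc1cc(OCc2ccccc2)cc(OCc2ccccc2)c1C(=O)O | intermediate
4 | 2,4-dihydroxybenzaldehyde | O=Cc1ccc(O)cc1O | starting material
5 | 2,4-bis(benzyloxy)-6-methylbenzoic trifluoroacetic anhydride | Cc1cc(OCc2ccccc2)cc(OCc2ccccc2)c1C(=O)OC(=O)C(F)(F)F | intermediate
6 | 4-formyl-3-hydroxyphenyl 2,4-bis(benzyloxy)-6-methylbenzoate | O=Cc1ccc(OC(=O)c2c(C)cc(OCc3ccccc3)cc2OCc2ccccc2)cc1O | intermediate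
7 | 3-(benzyloxy)-4-formylphenyl 2,4-bis(benzyloxy)-6-methylbenzoate | O=Cc1ccc(OC(=O)c2c(C)cc(OCc3ccccc3)cc2OCc2ccccc2)cc1OCc1ccccc1 | intermediate
8 | 2-(benzyloxy)-4-{[2,4-bis(benzyloxy)-6-methylbenzoyl]oxy}benzoic acid | O=C(O)c1ccc(OC(=O)c2c(C)cc(OCc3ccccc3)cc2OCc2ccccc2)cc1OCc1ccccc1 | intermediate
9 | 1-bromoheptane | CCCCCCCBr | starting material
10 | heptylmagnesium bromide | CCCCCCC[Mg]Br | intermediate
11 | dimethyl heptylboronate | CCCCCCCB(OC)OC | intermediate
12 | potassium heptyltrifluoroborate | [K+].CCCCCCC[B-](F)(F)F | intermediate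
13 | 2-(benzyloxy)-4-{[2,4-bis(benzyloxy)-6-methylbenzoyl]oxy}-6-heptylbenzoic acid | CCCCCCCc1cc(OC(=O)c2c(C)cc(OCc3ccccc3)cc2OCc2ccccc2)cc(OCc2ccccc2)c1C(=O)O | intermediate
14 | 4-[(2,4-dihydroxy-6-methylbenzoyl)oxy]-2-heptyl-6-hydroxybenzoic acid | CCCCCCCc1cc(OC(=O)c2c(C)cc(O)cc2O)cc(O)c1C(=O)O | target

**Step count**

Total: 8 steps. Longest linear sequence: 7 steps (steps 1, 2, 3, 4, 5, 7, 8); step 6 is a one-step side branch.

**Steps most likely to fail**

1. Step 7. Beta-hydride elimination from the heptylpalladium intermediate may outrun reductive elimination, the alkylboron reagent may be lost by protodeboronation, or the newly formed di-ortho-substituted acid may lose CO2 under the hot silver carbonate. The fallback gives up the C-H alkylation and brings the chain in with ring A. It sets out from acid 3 and comes back to the route at target 14.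
   - Purchased 5-heptylresorcinol (CCCCCCCc1cc(O)cc(O)c1) is formylated under Vilsmeier-Haack conditions (POCl3, DMF, then aqueous hydrolysis) to 2,4-dihydroxy-6-heptylbenzaldehyde F1.
   - Acid 3 is esterified onto the 4-hydroxyl of this aldehyde with (CF3CO)2O in toluene to give 4-formyl-3-heptyl-5-hydroxyphenyl 2,4-bis(benzyloxy)-6-methylbenzoate F2.
   - Pinnick oxidation (NaClO2, NaH2PO4, 2-methyl-2-butene) should give 4-{[2,4-bis(benzyloxy)-6-methylbenzoyl]oxy}-2-heptyl-6-hydroxybenzoic acid F3.
   - Hydrogenolysis of its two benzyl ethers (H2, 10% Pd/C, EtOAc) gives 14.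

2. Step 4. O-Alkylation of the hydrogen-bonded phenol may be slow enough that phenoxide or carbonate attacks the depside ester, leading to acyl transfer or cleavage. The fallback installs the benzyl ether before the ester exists. It sets out from aldehyde 4 and comes back at 7, replacing steps 3 and 4.
   - Selective allylation of the 4-hydroxyl (allyl bromide, K2CO3, acetone) gives 4-(allyloxy)-2-hydroxybenzaldehyde F4.
   - Benzylation (BnBr, K2CO3, DMF) gives 4-(allyloxy)-2-(benzyloxy)benzaldehyde F5.
   - Allyl transfer to methoxide (Pd(PPh3)4, K2CO3, MeOH) frees 2-(benzyloxy)-4-hydroxybenzaldehyde F6.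
   - The single phenol of this compound is esterified with acid 3 and (CF3CO)2O in toluene to give 7.

3. Step 5. Hypochlorous acid formed during the oxidation may chlorinate the electron-rich benzyloxy-substituted rings faster than the scavenger removes it. The fallback carries the ring A carboxyl at the acid oxidation level as an allyl ester. It sets out from acid 3 and comes back at acid 8.
   - Purchased 2,4-dihydroxybenzoic acid (O=C(O)c1ccc(O)cc1O) is converted with allyl bromide and KHCO3 in DMF into allyl 2,4-dihydroxybenzoate F7.
   - Acid 3 is esterified onto its 4-hydroxyl with (CF3CO)2O in toluene to give allyl 4-{[2,4-bis(benzyloxy)-6-methylbenzoyl]oxy}-2-hydroxybenzoate F8.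
   - Benzylation (BnBr, K2CO3, DMF) gives allyl 2-(benzyloxy)-4-{[2,4-bis(benzyloxy)-6-methylbenzoyl]oxy}benzoate F9.
   - Deallylation with Pd(PPh3)4 and PhSiH3 in CH2Cl2 at rt releases 8.

**Further compounds**

F1 | step 7 | 2,4-dihydroxy-6-heptylbenzaldehyde | CCCCCCCc1cc(O)cc(O)c1C=O
F2 | step 7 | 4-formyl-3-heptyl-5-hydroxyphenyl 2,4-bis(benzyloxy)-6-methylbenzoate | CCCCCCCc1cc(OC(=O)c2c(C)cc(OCc3ccccc3)cc2OCc2ccccc2)cc(O)c1C=O
F3 | step 7 | 4-{[2,4-bis(benzyloxy)-6-methylbenzoyl]oxy}-2-heptyl-6-hydroxybenzoic acid | CCCCCCCc1cc(OC(=O)c2c(C)cc(OCc3ccccc3)cc2OCc2ccccc2)cc(O)c1C(=O)O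
F4 | step 4 | 4-(allyloxy)-2-hydroxybenzaldehyde | C=CCOc1ccc(C=O)c(O)c1
F5 | step 4 | 4-(allyloxy)-2-(benzyloxy)benzaldehyde | C=CCOc1ccc(C=O)c(OCc2ccccc2)c1
F6 | step 4 | 2-(benzyloxy)-4-hydroxybenzaldehyde | O=Cc1ccc(O)cc1OCc1ccccc1
F7 | step 5 | allyl 2,4-dihydroxybenzoate | C=CCOC(=O)c1ccc(O)cc1O
F8 | step 5 | allyl 4-{[2,4-bis(benzyloxy)-6-methylbenzoyl]oxy}-2-hydroxybenzoate | C=CCOC(=O)c1ccc(OC(=O)c2c(C)cc(OCc3ccccc3)cc2OCc2ccccc2)cc1O
F9 | step 5 | allyl 2-(benzyloxy)-4-{[2,4-bis(benzyloxy)-6-methylbenzoyl]oxy}benzoate | C=CCOC(=O)c1ccc(OC(=O)c2c(C)cc(OCc3ccccc3)cc2OCc2ccccc2)cc1OCc1ccccc1
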